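**Retrosynthetic overview**
1. No ring is formed: the cyclohexene ring and its only stereocentre are bought as (S)-α-ionone 1 (reduced to ketone 2); the quinone ring is bought as 2,5-dimethoxy-1,4-benzoquinone.
2. Two-carbon extension of 2 with phosphonate 3 sets the E-trisubstituted olefin: enoate 4, then allylic alcohol 5, then carbonate 6.
3. Quinone partner: mono-demethylation of 7 gives hydroxyquinone 8, so OH and OMe are differentiated before coupling.
4. Key disconnection: the quinone C3–C1' bond of target 9, made last by a light-driven palladium allyl transfer from 6 to C3 of 8.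

Assumption: (S)-(−)-α-ionone of high enantiomeric purity is bought as the chiral-pool starting material; its stereocentre maps unchanged onto the (S)-centre of the target.

**Step 1**
Reactants: 1 (S)-α-ionone
Product: 2 (S)-dihydro-α-ionone, 4-[(1S)-2,6,6-trimethylcyclohex-2-en-1-yl]butan-2-one
Conditions: Cu(OAc)2·H2O (3 mol%), 1,2-(Ph2P)2C6H4 (3 mol%), (HMe2Si)2O (0.6 equiv), tBuOH (1.2 equiv), toluene, 0 °C to rt; aq. NaOH work-up
Reagents that add atoms: none
Why: Copper-hydride conjugate (1,4-) reduction: the phosphine-ligated monovalent copper hydride delivers hydride only to the enone β-carbon and tBuOH protonates the copper enolate; the isolated trisubstituted ring olefin is inert and the neutral medium does not deprotonate the γ-position, so the stereocentre is kept.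

**Step 2**
Reactants: 2 (S)-dihydro-α-ionone; 3 triethyl phosphonoacetate
Product: 4 ethyl (2E)-3-methyl-5-[(1S)-2,6,6-trimethylcyclohex-2-en-1-yl]pent-2-enoate
Conditions: NaH (1.3 equiv), 3 (1.4 equiv), THF, 0 °C then 60 °C; chromatography to remove the minor Z-ester (E/Z about 4:1)
Reagents that add atoms: none
Why: Horner–Wadsworth–Emmons olefination of a methyl ketone with a stabilised phosphonate anion gives mainly the E-enoate, and the isomers separate on silica; the stereocentre is remote and not enolisable.

**Step 3**
Reactants: 4 ethyl (2E)-3-methyl-5-[(1S)-2,6,6-trimethylcyclohex-2-en-1-yl]pent-2-enoate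
Product: 5 (2E)-3-methyl-5-[(1S)-2,6,6-trimethylcyclohex-2-en-1-yl]pent-2-en-1-ol
Conditions: iBu2AlH (2.3 equiv), CH2Cl2, −78 to 0 °C; aq. KNaC4H4O6 work-up
Reagents that add atoms: none
Why: 1,2-Reduction of the conjugated ester by the aluminium hydride gives the allylic alcohol without touching either olefin or the olefin geometry.

**Step 4**
Reactants: 5 (2E)-3-methyl-5-[(1S)-2,6,6-trimethylcyclohex-2-en-1-yl]pent-2-en-1-ol
Product: 6 methyl (2E)-3-methyl-5-[(1S)-2,6,6-trimethylcyclohex-2-en-1-yl]pent-2-en-1-yl carbonate
Conditions: ClCO2Me (1.5 equiv), pyridine (2 equiv), CH2Cl2, 0 °C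
Reagents that add atoms: methyl chloroformate COC(=O)Cl
Why: O-Acylation of a primary alcohol (carbonate formation) gives an allyl donor that ionises irreversibly with loss of CO2 and supplies its own base (methoxide).

**Step 5**
Reactants: 7 2,5-dimethoxy-1,4-benzoquinone
Product: 8 2-hydroxy-5-methoxy-1,4-benzoquinone
Conditions: NaOH (1.05 equiv), H2O/THF, 0 °C to rt; then 1 M HCl to pH 2
Reagents that add atoms: sodium hydroxide [Na+].[OH-]
Why: Saponification of a vinylogous ester by addition–elimination; the hydroxyquinonate anion formed is deactivated towards a second attack, so the hydrolysis stops at the mono-stage.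

**Step 6**
Reactants: 6 methyl (2E)-3-methyl-5-[(1S)-2,6,6-trimethylcyclohex-2-en-1-yl]pent-2-en-1-yl carbonate; 8 2-hydroxy-5-methoxy-1,4-benzoquinone (1.2 equiv)
Product: 9 2-hydroxy-5-methoxy-3-{(2E)-3-methyl-5-[(1S)-2,6,6-trimethylcyclohex-2-en-1-yl]pent-2-en-1-yl}-1,4-benzoquinone
Conditions: Pd2(dba)3 (2.5 mol%), degassed DMSO, 525 nm LEDs, 25 °C; neutral aqueous work-up
Reagents that add atoms: none
Why: Proposed new method: a light-triggered, phosphine-free Tsuji–Trost-type C-allylation in which zerovalent palladium ionises carbonate 6 (loss of CO2 and methoxide, which deprotonates 8) and the hydroxyquinonate chelates the η3-allyl divalent palladium through O1/O2 to give a red, thermally sluggish complex (compare the isolable allylpalladium β-diketonates); 525 nm excitation of its hydroxyquinonate-to-allylpalladium charge-transfer band should homolyse the Pd–allyl bond to a caged pair of the configurationally stable E-allyl radical and the ligand-centred radical (spin on C3, as in 1,3-dicarbonyl radicals), which recombine through the unhindered CH2 terminus at C3 and release zerovalent palladium, after which the trione tautomerises to 9; C3 is the enolate carbon so the position on the quinone is fixed, the E-olefin and the remote stereocentre are untouched, no new stereocentre forms, and neutral 8 and 9 absorb only weakly at 525 nm; the closest known reaction types are the thermal palladium-catalysed C-allylation of 2-hydroxy-1,4-naphthoquinone (lapachol synthesis) and the photolysis of η3-allylpalladium complexes to allyl radicals.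

**Compound list**
1 | (S)-α-ionone, (3E)-4-[(1S)-2,6,6-trimethylcyclohex-2-en-1-yl]but-3-en-2-one | CC(=O)/C=C/[C@@H]1C(C)=CCCC1(C)C | starting material
2 | (S)-dihydro-α-ionone, 4-[(1S)-2,6,6-trimethylcyclohex-2-en-1-yl]butan-2-one | CC(=O)CC[C@@H]1C(C)=CCCC1(C)C | intermediate
3 | triethyl phosphonoacetate | CCOC(=O)CP(=O)(OCC)OCC | starting material
4 | ethyl (2E)-3-methyl-5-[(1S)-2,6,6-trimethylcyclohex-2-en-1-yl]pent-2-enoate | CCOC(=O)/C=C(\C)CC[C@@H]1C(C)=CCCC1(C)C | intermediate
5 | (2E)-3-methyl-5-[(1S)-2,6,6-trimethylcyclohex-2-en-1-yl]pent-2-en-1-ol | OC/C=C(\C)CC[C@@H]1C(C)=CCCC1(C)C | intermediate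
6 | methyl (2E)-3-methyl-5-[(1S)-2,6,6-trimethylcyclohex-2-en-1-yl]pent-2-en-1-yl carbonate | COC(=O)OC/C=C(\C)CC[C@@H]1C(C)=CCCC1(C)C | intermediate
7 | 2,5-dimethoxy-1,4-benzoquinone | COC1=CC(=O)C(OC)=CC1=O | starting material
8 | 2-hydroxy-5-methoxy-1,4-benzoquinone | COC1=CC(=O)C(O)=CC1=O | intermediate
9 | 2-hydroxy-5-methoxy-3-{(2E)-3-methyl-5-[(1S)-2,6,6-trimethylcyclohex-2-en-1-yl]pent-2-en-1-yl}-1,4-benzoquinone | COC1=CC(=O)C(O)=C(C/C=C(\C)CC[C@@H]2C(C)=CCCC2(C)C)C1=O | target

**Totals**
Total step count: 6. Longest linear sequence: 5 (1 → 2 → 4 → 5 → 6 → 9).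

**Steps most likely to fail**

Step 6 (the new photochemical coupling). It may stall at the palladium chelate, give branched or O-allylated material, lose the allyl unit as a diene by β-hydride elimination, or suffer photoaddition of the quinone to the olefins. The fallback uses known chemistry. It sets out from alcohol 5 and hydroxyquinone 8 and comes back at target 9. The photochemical radical-pair manifold is given up for the classical two-electron Tsuji–Trost C-allylation that turns 2-hydroxy-1,4-naphthoquinone into lapachol: Pd(PPh3)4 (5 mol%), 1,4-dioxane, 80 °C, in the dark. The acidic hydroxyquinone activates the allylic hydroxyl, and the cationic phosphine-ligated π-allyl palladium is attacked outer-sphere at its CH2 terminus by C3 of the hydroxyquinonate. Water is the only by-product, and carbonate 6 can replace 5 if ionisation is slow. It makes no new compound (F0).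

Step 2 (olefin geometry). The E/Z ratio of about 4:1 may be lower, or the isomers may not separate cleanly. The fallback sets out from ketone 2 and comes back at ester 4. It replaces the olefination by syn-carbometalation of an alkyne, which fixes the E geometry mechanistically.
- Kinetic enolisation of 2 (LiN(iPr)2, THF, −78 °C) and trapping with ClP(O)(OEt)2 gives the enol phosphate diethyl 4-[(1S)-2,6,6-trimethylcyclohex-2-en-1-yl]but-1-en-2-yl phosphate F1.
- Elimination with more LiN(iPr)2 gives the terminal alkyne (6S)-6-(but-3-yn-1-yl)-1,5,5-trimethylcyclohex-1-ene F2.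
- Zirconium-catalysed methylalumination (Me3Al, Cp2ZrCl2 cat., CH2Cl2) gives the alkenylalane dimethyl{(1E)-2-methyl-4-[(1S)-2,6,6-trimethylcyclohex-2-en-1-yl]but-1-en-1-yl}alumane F3.
- Quenching F3 with ClCO2Et gives 4 as the E isomer only.

Step 1 (chemoselective conjugate reduction). Possible failures are 1,2-reduction, over-reduction, or erosion of the stereocentre through γ-deprotonation of the enone. The fallback sets out from 1 and comes back at 2. It switches to rhodium-catalysed 1,4-hydrosilylation under strictly neutral conditions: Et3SiH and RhCl(PPh3)3 (0.5 mol%), benzene, 50 °C. This gives the isolable silyl enol ether triethyl({4-[(1S)-2,6,6-trimethylcyclohex-2-en-1-yl]but-2-en-2-yl}oxy)silane F4 as an E/Z mixture. Dilute HCl in THF then hydrolyses F4 to 2.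

**Further compounds**
F1 | step 2 | diethyl 4-[(1S)-2,6,6-trimethylcyclohex-2-en-1-yl]but-1-en-2-yl phosphate | C=C(CC[C@@H]1C(C)=CCCC1(C)C)OP(=O)(OCC)OCC
F2 | step 2 | (6S)-6-(but-3-yn-1-yl)-1,5,5-trimethylcyclohex-1-ene | C#CCC[C@@H]1C(C)=CCCC1(C)C
F3 | step 2 | dimethyl{(1E)-2-methyl-4-[(1S)-2,6,6-trimethylcyclohex-2-en-1-yl]but-1-en-1-yl}alumane | C[Al](C)/C=C(\C)CC[C@@H]1C(C)=CCCC1(C)C
F4 | step 1 | triethyl({4-[(1S)-2,6,6-trimethylcyclohex-2-en-1-yl]but-2-en-2-yl}oxy)silane (E/Z mixture) | CC(O[Si](CC)(CC)CC)=CC[C@@H]1C(C)=CCCC1(C)C
F0 | step 6 | none | none
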